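**Plan**

- Each benzene ring is a 6-alkyl-2,4-dihydroxybenzoate (ester carbonyl on C1, OH on C2 and C4, CH2 chain on C6). Each ring is cut at C1–C2 and C5–C6, so that C1 and C6 are the sp carbons of an alk-2-ynoate and C2–C5, with both oxygens, come from a 1,3-bis(silyloxy)diene.
- The open-chain bis-ynoate that remains is cut at its three ester C–O bonds into tert-butyl (R)-3-hydroxybutanoate, (R)-5-silyloxyhex-2-ynoic acid, (R)-3-silyloxybutanoic acid and a dioxolane-masked (R)-7-silyloxy-5-oxooct-2-ynoic acid.
- Forward, the chain is joined from the tert-butyl ester end by three carbodiimide esterifications (two desilylations in between), each at an acyl carbon on an alkyne or a CH2 group.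
- Both benzene rings then arise together in one twofold Diels–Alder/retro-Diels–Alder reaction that consumes two molecules of the dimedone-derived diene, and one aqueous acid treatment frees the acid, the ketone and the alcohol.
- All four stereocentres (all R) are carbinol carbons bought from the chiral pool: (R)-pent-4-yn-2-ol, tert-butyl (R)-3-hydroxybutanoate and methyl (R)-3-hydroxybutanoate (used twice). No C–O bond at a stereocentre is broken, so none is made or inverted.

Key step: step 16

Remark: the four stereocentres are read from the SMILES as R; the ynoic acids 4 and 19 are taken to be stable enough to be used directly after extraction. TBS = tert-butyldimethylsilyl, TMS = trimethylsilyl.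

**Route**

Step 1
Reactants: 1 (R)-pent-4-yn-2-ol
Product: 2 (R)-tert-butyldimethyl(pent-4-yn-2-yloxy)silane
Conditions: TBSCl, imidazole, CH2Cl2, 0 → 23 °C
Reagents that add atoms: tert-butyldimethylsilyl chloride (TBSCl), CC(C)(C)[Si](C)(C)Cl
Why: Imidazole-mediated O-silylation of a secondary alcohol is routine, leaves the stereocentre alone and removes the acidic OH before acetylide formation.

Step 2
Reactants: 2 (R)-tert-butyldimethyl(pent-4-yn-2-yloxy)silane
Product: 4 (R)-5-(TBSO)hex-2-ynoic acid, via lithium acetylide 3 (not isolated)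
Conditions: n-BuLi, THF, −78 °C; CO2, −78 → 0 °C; cold 1 M HCl to pH 3
Reagents that add atoms: carbon dioxide, O=C=O
Why: The terminal alkyne C–H is the only acidic site left, so lithiation and carboxylation of the acetylide (the standard alk-2-ynoic acid synthesis) should be clean, and the TBS ether withstands the brief cold acidification.

Step 3
Reactants: 4 (R)-5-(TBSO)hex-2-ynoic acid; 5 tert-butyl (R)-3-hydroxybutanoate
Product: 6 tert-butyl (R)-3-{[(R)-5-(TBSO)hex-2-ynoyl]oxy}butanoate
Conditions: DCC, DMAP (cat.), CH2Cl2, −20 → 0 °C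
Reagents that add atoms: none
Why: Steglich esterification engages an acyl carbon on a slim sp centre, so the secondary alcohol is acylated easily with retention (its C–O bond is not broken), while low temperature and only catalytic DMAP limit conjugate addition to the ynoate and ynoate-to-allenoate isomerization.

Step 4
Reactants: 6 tert-butyl (R)-3-{[(R)-5-(TBSO)hex-2-ynoyl]oxy}butanoate
Product: 7 tert-butyl (R)-3-{[(R)-5-hydroxyhex-2-ynoyl]oxy}butanoate
Conditions: HF·pyridine, pyridine, THF, 0 → 23 °C
Reagents that add atoms: none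
Why: Buffered HF·pyridine cleaves the secondary silyl ether through Si–F bond formation under non-basic conditions that leave the tert-butyl ester, the ynoate and the elimination-prone 3-acyloxybutanoate untouched.

Step 5
Reactants: 8 methyl (R)-3-hydroxybutanoate
Product: 9 methyl (R)-3-(TBSO)butanoate
Conditions: TBSCl, imidazole, DMF, 0 → 23 °C
Reagents that add atoms: tert-butyldimethylsilyl chloride (TBSCl), CC(C)(C)[Si](C)(C)Cl
Why: Standard silylation protects the β-hydroxyl of the chiral-pool ester so that the carboxyl group can later be activated without self-acylation, and the stereocentre is not involved.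

Step 6
Reactants: 9 methyl (R)-3-(TBSO)butanoate
Product: 10 (R)-3-(TBSO)butanoic acid
Conditions: LiOH, THF/MeOH/H2O, 0 → 23 °C; cold 1 M HCl to pH 3
Reagents that add atoms: lithium hydroxide, [Li+].[OH-]
Why: Saponification of a methyl ester with LiOH is well known for β-silyloxy esters, since silanolate is too poor a leaving group for E1cB elimination and the carbinol centre is not enolizable.

Step 7
Reactants: 7 tert-butyl (R)-3-{[(R)-5-hydroxyhex-2-ynoyl]oxy}butanoate; 10 (R)-3-(TBSO)butanoic acid
Product: 11 tert-butyl (R)-3-{[(R)-5-{[(R)-3-(TBSO)butanoyl]oxy}hex-2-ynoyl]oxy}butanoate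
Conditions: DCC, DMAP (cat.), CH2Cl2, 0 °C
Reagents that add atoms: none
Why: Steglich esterification of an unhindered aliphatic acid with the homopropargylic secondary alcohol occurs at the acyl carbon only, so all stereocentres are retained, and catalytic DMAP at 0 °C is too weak a base to eliminate the 3-acyloxybutanoate.

Step 8
Reactants: 11 tert-butyl (R)-3-{[(R)-5-{[(R)-3-(TBSO)butanoyl]oxy}hex-2-ynoyl]oxy}butanoate
Product: 12 tert-butyl (R)-3-{[(R)-5-{[(R)-3-hydroxybutanoyl]oxy}hex-2-ynoyl]oxy}butanoate
Conditions: HF·pyridine, pyridine, THF, 0 → 23 °C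
Reagents that add atoms: none
Why: Fluoride-driven desilylation under pyridine-buffered conditions frees the β-hydroxyl without base, so neither retro-oxa-Michael loss of an acyloxy group nor acyl migration should occur and the tert-butyl ester persists.

Step 9
Reactants: 10 (R)-3-(TBSO)butanoic acid
Product: 14 methyl (R)-5-(TBSO)-3-oxohexanoate, via acyl imidazolide 13 (not isolated)
Conditions: CDI, THF, 23 °C; Mg(O2CCH2CO2Me)2, THF, 23 → 45 °C; cold dilute HCl work-up
Reagents that add atoms: magnesium bis(methyl malonate), COC(=O)CC(=O)[O-].COC(=O)CC(=O)[O-].[Mg+2]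
Why: In this Masamune-type chain extension the acyl imidazolide C-acylates the magnesium enolate of the malonate half-ester under nearly neutral conditions, and decarboxylation gives the β-keto ester without elimination of the β-silyloxy group.

Step 10
Reactants: 14 methyl (R)-5-(TBSO)-3-oxohexanoate
Product: 15 methyl 2-{2-[(R)-2-(TBSO)propyl]-1,3-dioxolan-2-yl}acetate
Conditions: Me3SiOCH2CH2OSiMe3, TMSOTf (cat.), CH2Cl2, −78 → −20 °C; pyridine quench
Reagents that add atoms: 1,2-bis(trimethylsilyloxy)ethane, C[Si](C)(C)OCCO[Si](C)(C)C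
Why: Noyori ketalization transfers the glycol from its bis-silyl ether to the ketone under aprotic, catalytic silyl triflate conditions at low temperature, driven by Si–O–Si bond formation, so the alkyl TBS ether survives and the β-silyloxy ketone does not eliminate.

Step 11
Reactants: 15 methyl 2-{2-[(R)-2-(TBSO)propyl]-1,3-dioxolan-2-yl}acetate
Product: 16 2-{2-[(R)-2-(TBSO)propyl]-1,3-dioxolan-2-yl}acetaldehyde
Conditions: i-Bu2AlH, CH2Cl2, −78 °C; MeOH, then aq. KNaC4H4O6
Reagents that add atoms: none
Why: Partial reduction of a methyl ester by i-Bu2AlH at −78 °C stops at the aldehyde because the tetrahedral aluminium hemiacetal, chelated by a dioxolane oxygen, collapses only on work-up.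

Step 12
Reactants: 16 2-{2-[(R)-2-(TBSO)propyl]-1,3-dioxolan-2-yl}acetaldehyde
Product: 17 2-[(R)-2-(TBSO)propyl]-2-(prop-2-yn-1-yl)-1,3-dioxolane
Conditions: dimethyl (1-diazo-2-oxopropyl)phosphonate, K2CO3, MeOH, 0 → 23 °C
Reagents that add atoms: dimethyl (1-diazo-2-oxopropyl)phosphonate, COP(=O)(OC)C(=[N+]=[N-])C(C)=O
Why: The Ohira–Bestmann variant of the Seyferth–Gilbert homologation converts the aldehyde into the terminal alkyne by Horner–Wadsworth–Emmons olefination, loss of N2 and 1,2-hydride shift under mild carbonate/methanol conditions, so the propargylic ketal is built without passing through a free β,γ-alkynyl ketone.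

Step 13
Reactants: 17 2-[(R)-2-(TBSO)propyl]-2-(prop-2-yn-1-yl)-1,3-dioxolane
Product: 19 4-{2-[(R)-2-(TBSO)propyl]-1,3-dioxolan-2-yl}but-2-ynoic acid, via lithium acetylide 18 (not isolated)
Conditions: n-BuLi, THF, −78 °C; CO2, −78 → 0 °C; cold dilute HCl to pH 3, immediate extraction
Reagents that add atoms: carbon dioxide, O=C=O
Why: As in step 2, acetylide formation and carboxylation give the alk-2-ynoic acid, and careful acidification with immediate extraction spares the dioxolane and the silyl ether.

Step 14
Reactants: 12 tert-butyl (R)-3-{[(R)-5-{[(R)-3-hydroxybutanoyl]oxy}hex-2-ynoyl]oxy}butanoate; 19 4-{2-[(R)-2-(TBSO)propyl]-1,3-dioxolan-2-yl}but-2-ynoic acid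
Product: 20 acyclic bis-ynoate tetraester (tert-butyl ester, dioxolane, TBS ether)
Conditions: DCC, DMAP (cat.), CH2Cl2, −20 → 0 °C
Reagents that add atoms: none
Why: The third Steglich esterification again uses an sp-bound acyl carbon, so no hindered benzoate ever has to be esterified, the alcohol configuration is retained, and the low base load spares the γ-CH2 of the ynoate and both 3-acyloxybutanoates.

Step 15
Reactants: 21 dimedone
Product: 22 5,5-dimethyl-1,3-bis(trimethylsilyloxy)cyclohexa-1,3-diene
Conditions: TMSOTf (2.2 equiv), Et3N, Et2O, 0 → 23 °C; distillation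
Reagents that add atoms: trimethylsilyl trifluoromethanesulfonate (TMSOTf), C[Si](C)(C)OS(=O)(=O)C(F)(F)F
Why: Twofold soft enolization and O-silylation of the cyclic 1,3-diketone with a silyl triflate and triethylamine gives the conjugated bis(silyl enol ether), and the symmetry of dimedone allows only one such 1,3-bis(silyloxy)-1,3-diene.

Step 16
Reactants: 20 acyclic bis-ynoate tetraester; 22 5,5-dimethyl-1,3-bis(trimethylsilyloxy)cyclohexa-1,3-diene (two molecules are consumed per molecule of 20, one at each ynoate)
Product: 25 protected Hansforester I (tert-butyl ester / dioxolane / TBS ether; all four phenols free), via twofold bicyclo[2.2.2]octadiene cycloadduct 23 (not isolated), via tetrakis(trimethylsilyl) aryl ether 24 (not isolated)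
Conditions: 22 (excess, at least 2 equiv), neat, 140 °C, sealed tube under argon; then MeOH, citric acid (cat.), 23 °C
Reagents that add atoms: 5,5-dimethyl-1,3-bis(trimethylsilyloxy)cyclohexa-1,3-diene (second molecule of 22, for the second ynoate), CC1(C)CC(O[Si](C)(C)C)=CC(O[Si](C)(C)C)=C1
Why: Each electron-poor ynoate acts as the 2π partner and one molecule of the electron-rich diene 22 as the 4π partner of a thermal, asynchronous normal-demand [4+2] cycloaddition, so that one molecule of 20 takes up two molecules of 22; each bicyclo[2.2.2]octa-2,5-diene unit of 23 then undergoes a retro-[4+2] that expels its CMe2–CH2 bridge as isobutene, which is irreversible because a benzene ring is gained. The closest known reaction type is the thermal Diels–Alder/retro-Diels–Alder (Alder–Rickert-type) benzannulation of alk-2-ynoate esters, macrocyclic ynolides included, with 1,3-bis(silyloxy)cyclohexa-1,3-dienes, run here twice on one chain. Ring 1 and ring 2 each close by intermolecular [4+2] cycloaddition that forms C1–C2 and C5–C6 (four C–C bonds in all) and become aromatic by cycloreversion, after which methanol with a trace of citric acid should cleave the four labile aryl trimethylsilyl ethers of 24 but not the alkyl TBS ether, the dioxolane or the tert-butyl ester. No lasting stereocentre is created (the bridgeheads of 23 vanish on aromatization), and the four existing carbinol centres are remote from the reacting carbons and see only neutral heat. The selectivity needed is regiochemical: the unsubstituted diene terminus, the most nucleophilic carbon because both silyloxy groups push electron density onto it, bonds to the electrophilic β-carbon of each ynoate, so the oxygen-bearing terminus becomes C2 next to the ester carbon and the 2,4-dihydroxy-6-alkyl pattern results. The two ynoates are electronically alike and insulated from one another by saturated carbons, so an excess of diene should take both to completion independently.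

Step 17
Reactants: 25 protected Hansforester I (tert-butyl ester / dioxolane / TBS ether)
Product: 26 Hansforester I
Conditions: TFA/CH2Cl2/H2O, 0 → 23 °C
Reagents that add atoms: water, O
Why: Aqueous trifluoroacetic acid should ionize the tert-butyl ester (alkyl–oxygen cleavage with loss of isobutene), cleave the secondary TBS ether and hydrolyse the dioxolane in one pot, while the three secondary-alkyl ester links and the phenols are inert to acid and the water content and low temperature restrain dehydration of the emerging β-hydroxy ketone.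

**Compound list**

1 | (R)-pent-4-yn-2-ol | C#CC[C@@H](C)O | starting material
2 | (R)-tert-butyldimethyl(pent-4-yn-2-yloxy)silane | C#CC[C@@H](C)O[Si](C)(C)C(C)(C)C | intermediate
3 | [(R)-4-(tert-butyldimethylsilyloxy)pent-1-yn-1-yl]lithium (lithium acetylide of 2) | [Li]C#CC[C@@H](C)O[Si](C)(C)C(C)(C)C | intermediate
4 | (R)-5-(tert-butyldimethylsilyloxy)hex-2-ynoic acid | C[C@H](CC#CC(=O)O)O[Si](C)(C)C(C)(C)C | intermediate
5 | tert-butyl (R)-3-hydroxybutanoate | C[C@@H](O)CC(=O)OC(C)(C)C | starting material
6 | tert-butyl (R)-3-{[(R)-5-(tert-butyldimethylsilyloxy)hex-2-ynoyl]oxy}butanoate | C[C@H](CC#CC(=O)O[C@H](C)CC(=O)OC(C)(C)C)O[Si](C)(C)C(C)(C)C | intermediate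
7 | tert-butyl (R)-3-{[(R)-5-hydroxyhex-2-ynoyl]oxy}butanoate | C[C@H](CC#CC(=O)O[C@H](C)CC(=O)OC(C)(C)C)O | intermediate
8 | methyl (R)-3-hydroxybutanoate | C[C@@H](O)CC(=O)OC | starting material
9 | methyl (R)-3-(tert-butyldimethylsilyloxy)butanoate | C[C@@H](O[Si](C)(C)C(C)(C)C)CC(=O)OC | intermediate
10 | (R)-3-(tert-butyldimethylsilyloxy)butanoic acid | C[C@@H](O[Si](C)(C)C(C)(C)C)CC(=O)O | intermediate
11 | tert-butyl (R)-3-{[(R)-5-{[(R)-3-(tert-butyldimethylsilyloxy)butanoyl]oxy}hex-2-ynoyl]oxy}butanoate | C[C@H](CC#CC(=O)O[C@H](C)CC(=O)OC(C)(C)C)OC(=O)C[C@@H](C)O[Si](C)(C)C(C)(C)C | intermediate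
12 | tert-butyl (R)-3-{[(R)-5-{[(R)-3-hydroxybutanoyl]oxy}hex-2-ynoyl]oxy}butanoate | C[C@H](CC#CC(=O)O[C@H](C)CC(=O)OC(C)(C)C)OC(=O)C[C@@H](C)O | intermediate
13 | (R)-3-(tert-butyldimethylsilyloxy)-1-(imidazol-1-yl)butan-1-one (acyl imidazolide of 10) | C[C@@H](O[Si](C)(C)C(C)(C)C)CC(=O)n1ccnc1 | intermediate
14 | methyl (R)-5-(tert-butyldimethylsilyloxy)-3-oxohexanoate | C[C@@H](O[Si](C)(C)C(C)(C)C)CC(=O)CC(=O)OC | intermediate
15 | methyl 2-{2-[(R)-2-(tert-butyldimethylsilyloxy)propyl]-1,3-dioxolan-2-yl}acetate | C[C@@H](O[Si](C)(C)C(C)(C)C)CC1(CC(=O)OC)OCCO1 | intermediate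
16 | 2-{2-[(R)-2-(tert-butyldimethylsilyloxy)propyl]-1,3-dioxolan-2-yl}acetaldehyde | C[C@@H](O[Si](C)(C)C(C)(C)C)CC1(CC=O)OCCO1 | intermediate
17 | 2-[(R)-2-(tert-butyldimethylsilyloxy)propyl]-2-(prop-2-yn-1-yl)-1,3-dioxolane | C[C@@H](O[Si](C)(C)C(C)(C)C)CC1(CC#C)OCCO1 | intermediate
18 | lithium acetylide of 17: (3-{2-[(R)-2-(tert-butyldimethylsilyloxy)propyl]-1,3-dioxolan-2-yl}prop-1-yn-1-yl)lithium | C[C@@H](O[Si](C)(C)C(C)(C)C)CC1(CC#C[Li])OCCO1 | intermediate
19 | 4-{2-[(R)-2-(tert-butyldimethylsilyloxy)propyl]-1,3-dioxolan-2-yl}but-2-ynoic acid | C[C@@H](O[Si](C)(C)C(C)(C)C)CC1(CC#CC(=O)O)OCCO1 | intermediate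
20 | acyclic bis-ynoate tetraester: tert-butyl (R)-3-{[(R)-5-{[(R)-3-({4-[2-((R)-2-(tert-butyldimethylsilyloxy)propyl)-1,3-dioxolan-2-yl]but-2-ynoyl}oxy)butanoyl]oxy}hex-2-ynoyl]oxy}butanoate | C[C@H](CC#CC(=O)O[C@H](C)CC(=O)OC(C)(C)C)OC(=O)C[C@@H](C)OC(=O)C#CCC1(C[C@@H](C)O[Si](C)(C)C(C)(C)C)OCCO1 | intermediate
21 | dimedone (5,5-dimethylcyclohexane-1,3-dione) | CC1(C)CC(=O)CC(=O)C1 | starting material
22 | 5,5-dimethyl-1,3-bis(trimethylsilyloxy)cyclohexa-1,3-diene | CC1(C)CC(O[Si](C)(C)C)=CC(O[Si](C)(C)C)=C1 | intermediate
23 | twofold cycloadduct of 20 with two molecules of 22: each C≡C–CO2R unit has become a 3-alkyl-8,8-dimethyl-1,5-bis(trimethylsilyloxy)bicyclo[2.2.2]octa-2,5-diene-2-carboxylate (mixture of bridgehead diastereomers) | C[C@H](CC1=C(C(=O)O[C@H](C)CC(=O)OC(C)(C)C)C2(O[Si](C)(C)C)C=C(O[Si](C)(C)C)C1C(C)(C)C2)OC(=O)C[C@@H](C)OC(=O)C1=C(CC3(C[C@@H](C)O[Si](C)(C)C(C)(C)C)OCCO3)C2C(O[Si](C)(C)C)=CC1(O[Si](C)(C)C)CC2(C)C | intermediate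
24 | tetrakis(trimethylsilyl) aryl ether of 25 (both rings as 2,4-bis(trimethylsilyloxy)benzoates) | C[C@H](Cc1cc(O[Si](C)(C)C)cc(O[Si](C)(C)C)c1C(=O)O[C@H](C)CC(=O)OC(C)(C)C)OC(=O)C[C@@H](C)OC(=O)c1c(O[Si](C)(C)C)cc(O[Si](C)(C)C)cc1CC1(C[C@@H](C)O[Si](C)(C)C(C)(C)C)OCCO1 | intermediate
25 | protected Hansforester I: tert-butyl (R)-3-{[2,4-dihydroxy-6-((R)-2-{[(R)-3-({2,4-dihydroxy-6-[(2-{(R)-2-(tert-butyldimethylsilyloxy)propyl}-1,3-dioxolan-2-yl)methyl]benzoyl}oxy)butanoyl]oxy}propyl)benzoyl]oxy}butanoate | C[C@H](Cc1cc(O)cc(O)c1C(=O)O[C@H](C)CC(=O)OC(C)(C)C)OC(=O)C[C@@H](C)OC(=O)c1c(O)cc(O)cc1CC1(C[C@@H](C)O[Si](C)(C)C(C)(C)C)OCCO1 | intermediate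
26 | Hansforester I: (R)-3-{[2,4-dihydroxy-6-((R)-2-{[(R)-3-({2,4-dihydroxy-6-[(R)-4-hydroxy-2-oxopentyl]benzoyl}oxy)butanoyl]oxy}propyl)benzoyl]oxy}butanoic acid | C[C@H](Cc1cc(O)cc(O)c1C(=O)O[C@H](C)CC(=O)O)OC(=O)C[C@@H](C)OC(=O)c1c(O)cc(O)cc1CC(=O)C[C@@H](C)O | target

**Step count and risks**

Total step count: 17.
Longest linear sequence: 10 steps (8 → 9 → 10 → 14 → 15 → 16 → 17 → 19 → 20 → 25 → 26; steps 5, 6, 9, 10, 11, 12, 13, 14, 16, 17).

Three steps most likely to fail:

Step 16. The second cycloaddition may stall after one ring has formed. The diene terminus flanked by the gem-dimethyl group may also bond too slowly to the ynoate β-carbon beside the quaternary dioxolane carbon, so that thermal degradation of the chain (ynoate isomerization, ene pathways) overtakes ring formation. The fallback changes the 4π partner and the fragment that is expelled. Cyclohexane-1,3-dione is bis-silylated (TMSOTf, Et3N, Et2O) to 1,3-bis(trimethylsilyloxy)cyclohexa-1,3-diene F1, whose nucleophilic terminus has no quaternary neighbour. Heating 20 with an excess of F1 (at least two equivalents, o-dichlorobenzene, 160–180 °C) should give the twofold bicyclo[2.2.2]octadiene adduct F2, which aromatizes by Alder–Rickert loss of ethene. This fallback sets out from 20 and comes back to the route at the tetrakis(trimethylsilyl) ether 24, which is methanolysed to 25 as before.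

Step 17. The tert-butyl cation released in strong protic acid may alkylate the electron-rich resorcinol rings. Prolonged acid may also dehydrate the β-hydroxy ketone or let the enol of the benzylic ketone close onto the neighbouring benzoate, which would form an isocoumarin and cut the chain. The fallback cleaves the tert-butyl ester by silyl transfer instead of protonation. Treating 25 with TMSOTf and 2,6-lutidine (CH2Cl2, 0 °C) should give the trimethylsilyl ester with four silylated phenols F3, the tert-butyl group leaving as isobutene in a buffered medium. Without isolation, dilute aqueous HCl in THF (0 → 23 °C) then hydrolyses the silyl ester, the aryl silyl ethers, the TBS ether and the dioxolane. This fallback sets out from 25 and comes back at 26.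

Step 12. In K2CO3/MeOH the enolizable β,β-dialkoxy aldehyde may undergo β-elimination with opening of the dioxolane, or aldol self-condensation, faster than it is olefinated by the diazophosphonate anion. The fallback is a dibromoolefination without alkoxide base followed by Corey–Fuchs rearrangement. Aldehyde 16 with CBr4, PPh3 and Et3N (CH2Cl2, 0 °C) should give 2-[(R)-2-(tert-butyldimethylsilyloxy)propyl]-2-(3,3-dibromoprop-2-en-1-yl)-1,3-dioxolane F4. Two equivalents of n-BuLi (THF, −78 °C) then convert F4 directly into the lithium acetylide 18, which is quenched with CO2 as in step 13. This fallback sets out from 16 and comes back at 18 and hence 19, bypassing the free alkyne 17.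

**Further compounds**

F1 | step 16 | 1,3-bis(trimethylsilyloxy)cyclohexa-1,3-diene | C[Si](C)(C)OC1=CC(O[Si](C)(C)C)=CCC1
F2 | step 16 | twofold bicyclo[2.2.2]octadiene adduct of 20 with two molecules of F1 (as 23 but without the gem-dimethyl groups; mixture of bridgehead diastereomers) | C[C@H](CC1=C(C(=O)O[C@H](C)CC(=O)OC(C)(C)C)C2(O[Si](C)(C)C)C=C(O[Si](C)(C)C)C1CC2)OC(=O)C[C@@H](C)OC(=O)C1=C(CC3(C[C@@H](C)O[Si](C)(C)C(C)(C)C)OCCO3)C2C(O[Si](C)(C)C)=CC1(O[Si](C)(C)C)CC2
F3 | step 17 | trimethylsilyl ester of 25 with all four phenols as trimethylsilyl ethers (TBS ether and dioxolane intact) | C[C@H](Cc1cc(O[Si](C)(C)C)cc(O[Si](C)(C)C)c1C(=O)O[C@H](C)CC(=O)O[Si](C)(C)C)OC(=O)C[C@@H](C)OC(=O)c1c(O[Si](C)(C)C)cc(O[Si](C)(C)C)cc1CC1(C[C@@H](C)O[Si](C)(C)C(C)(C)C)OCCO1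
F4 | step 12 | 2-[(R)-2-(tert-butyldimethylsilyloxy)propyl]-2-(3,3-dibromoprop-2-en-1-yl)-1,3-dioxolane | C[C@@H](O[Si](C)(C)C(C)(C)C)CC1(CC=C(Br)Br)OCCO1
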